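**Retrosynthetic overview**

1. Target 1 is reached by late oxidation-level changes only: the γ-lactone (last ring formed) and the enal both come from 2-(hydroxymethyl)vinyl groups, the C8/C9 cis-diol from dihydroxylation of a C8=C9 alkene, and the oxirane (second-last ring) from invertive closure of a C1 mesylate.
2. The axial C6 angelate comes from hydride reduction of a C6 ketone unmasked from a dimethyl ketal; the C7 stereocentre and the C8=C9 alkene come together from a palladium/formate reductive transposition of a C9 allylic carbonate.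
3. C5, C10 and C1 are set in one three-component coupling (alkenyl cuprate, enone, silyloxyacetaldehyde), steered by a temporary C7 stereocentre.
4. That relay centre and all six ring carbons come from o-cresol 2: oxidative dearomatisation to the achiral quinone monoketal 3 and catalytic enantioselective alkenylation in the same flask (key step); both three-carbon side chains come from 2-bromoallyl alcohol 4.
5. Ring order: the carbocycle is the former arene ring of 2 (never rebuilt), then the oxirane, then the lactone.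

Convention (one line): ring carbons are numbered as in the elemane skeleton (C10 quaternary, C9 CH–OH, C8 lactone O–CH, C7 lactone C–CH, C6 CH–O-angeloyl, C5 CH bearing the acrolein unit, C1/C2 the oxirane CH/CH2); β is the face of the C10 methyl group in 1, α the opposite face; TBSO = tert-butyldimethylsilyloxy.

**Route**

Step 1
Reactants: 4 2-bromoprop-2-en-1-ol
Product: 5 (2-bromoprop-2-en-1-yloxy)(tert-butyl)dimethylsilane
Conditions: TBSCl, imidazole, CH2Cl2, 0 °C to rt
Reagents that add atoms: tert-butyldimethylsilyl chloride, CC(C)(C)[Si](C)(C)Cl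
Why: Routine silyl ether formation on a primary allylic alcohol; no stereocentre is involved.

Step 2
Reactants: 5 (2-bromoprop-2-en-1-yloxy)(tert-butyl)dimethylsilane
Product: 6 2-[3-(TBSO)prop-1-en-2-yl]-4,4,5,5-tetramethyl-1,3,2-dioxaborolane
Conditions: B2pin2 (1.1 equiv), PdCl2(PPh3)2 (3 mol %), PPh3 (6 mol %), KOPh (1.5 equiv), toluene, 50 °C
Reagents that add atoms: bis(pinacolato)diboron, CC1(C)OB(OC1(C)C)B1OC(C)(C)C(C)(C)O1
Why: Miyaura borylation of a 1-alkenyl bromide: zerovalent palladium formed in the flask inserts into the C–Br bond, phenoxide replaces bromide on palladium and the resulting phenoxo complex transmetalates with the diboron reagent, the weak base KOPh suppressing Suzuki homocoupling; no stereocentre is involved.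

Step 3
Reactants: 2 o-cresol; 6 2-[3-(TBSO)prop-1-en-2-yl]-4,4,5,5-tetramethyl-1,3,2-dioxaborolane
Product: 8 (5R)-4,4-dimethoxy-2-methyl-5-[3-(TBSO)prop-1-en-2-yl]cyclohex-2-en-1-one (C7 side chain α), via 4-methoxy-2-methylphenol 7 (not isolated), via quinone monoketal 3 (not isolated)
Conditions: PhI(OAc)2 (2.0 equiv), MeOH, 0 °C to rt; evaporate; then 6 (1.5 equiv), [RhCl(C2H4)2]2 (2.5 mol %), (R)-BINAP (6 mol %), KOH, 1,4-dioxane/H2O (10:1), 35 °C
Reagents that add atoms: methanol, CO
Why: Proposed new method: the trivalent-iodine oxidation of a para-unsubstituted phenol in methanol to its para-quinone monoketal (through 7) and the Hayashi–Miyaura rhodium/BINAP 1,4-addition of an alkenylboron reagent are each established and are here run in one flask (closest known reaction type: rhodium-catalysed asymmetric addition of organoboron reagents to isolated quinone monoketals); the spent oxidant is only PhI and acetate, KOH neutralises the acid, the α-methyl enone half of 3 is inert to the alkenylrhodium species so only the C7=C8 enone reacts, and (R)-BINAP is chosen because the cyclohexenone model places the alkenyl group on the α face (5R), a centre used only as a relay and erased in step 5.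

Step 4
Reactants: 8 (5R)-4,4-dimethoxy-2-methyl-5-[3-(TBSO)prop-1-en-2-yl]cyclohex-2-en-1-one; 5 (2-bromoprop-2-en-1-yloxy)(tert-butyl)dimethylsilane; 9 (tert-butyldimethylsilyloxy)acetaldehyde
Product: 14 6,6-dimethoxy-10β-methyl-10α-[(1S)-1-(methylsulfonyloxy)-2-(TBSO)ethyl]-5β,7α-bis[3-(TBSO)prop-1-en-2-yl]cyclohexan-9-one, via alkenyllithium 10 (not isolated), via lithium dialkenylcuprate 11 (not isolated), via lithium enolate 12 (not isolated), via lithium aldolate 13 (not isolated)
Conditions: 5 (2.2 equiv), t-BuLi (4.4 equiv), Et2O, −78 °C; CuBr·SMe2 (1.1 equiv), −78 to −40 °C; 8, THF, −78 to −30 °C; 9, −78 °C; MsCl, −78 to 0 °C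
Reagents that add atoms: methanesulfonyl chloride, CS(=O)(=O)Cl
Why: Three-component conjugate addition–aldol coupling with O-sulfonylation of the aldolate, the cuprate being made by bromine–lithium exchange on 5 at −78 °C (where the 2-lithioallyl ether is stable) and transmetalation to copper: the cuprate adds to C5 anti to the C7 substituent (1,3-trans rule for 5-substituted cyclohexenones, giving 5β), the tetrasubstituted enolate is attacked by the aldehyde on the α face anti to the new C5 group (giving 10β-methyl), a Zimmerman–Traxler chair with the CH2OTBS group equatorial gives the (1S)-carbinol, deliberately the opposite of the oxirane configuration because the closure in step 11 inverts C1, and the mesylate cannot eliminate because C10 is quaternary.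

Step 5
Reactants: 14 keto mesylate
Product: 15 6,6-dimethoxy-10β-methyl-10α-[(1S)-1-(methylsulfonyloxy)-2-(TBSO)ethyl]-5β,7-bis[3-(TBSO)prop-1-en-2-yl]cyclohex-7-en-9-one
Conditions: IBX (2.5 equiv), DMSO/fluorobenzene (1:2), 70 °C
Reagents that add atoms: none
Why: IBX dehydrogenation of a ketone to its enone can only occur across C8–C7 because C10 is quaternary; it removes the relay stereocentre at C7 after it has passed its information to C5, C10 and C1.

Step 6
Reactants: 15 dienone mesylate
Product: 17 methyl carbonate of the 9β-allylic alcohol (C7=C8 alkene; other groups as in 15), via allylic aluminium alkoxide 16 (not isolated)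
Conditions: i-Bu2AlH (1.2 equiv), CH2Cl2, −78 °C; then pyridine, DMAP, ClCO2Me, −78 to 0 °C
Reagents that add atoms: methyl chloroformate, COC(=O)Cl
Why: 1,2-Reduction of the cross-conjugated enone followed by acylation of the aluminium alkoxide in the same flask (reductive acylation); hydride enters C9 from the α face, anti to the pseudo-axial C10 methyl group, so the oxygen is 9β.

Step 7
Reactants: 17 allylic methyl carbonate
Product: 18 6,6-dimethoxy-10β-methyl-10α-[(1S)-1-(methylsulfonyloxy)-2-(TBSO)ethyl]-5β,7β-bis[3-(TBSO)prop-1-en-2-yl]cyclohex-8-ene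
Conditions: Pd(OAc)2 (5 mol %), n-Bu3P (10 mol %), HCO2H, Et3N, THF, 40 °C
Reagents that add atoms: none
Why: Tsuji–Mandai formate hydrogenolysis with allylic transposition: zerovalent palladium ionises the 9β-carbonate with inversion, sits on the α face and delivers hydride from there to the more substituted terminus C7, which gives the less substituted C8=C9 alkene and places the C7 side chain β, cis to the C5 side chain (a relationship not reachable by direct nucleophilic addition).

Step 8
Reactants: 18 diene ketal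
Product: 19 10β-methyl-10α-[(1S)-1-(methylsulfonyloxy)-2-(TBSO)ethyl]-5β,7β-bis[3-(TBSO)prop-1-en-2-yl]cyclohex-8-en-6-one
Conditions: 10 % aq. oxalic acid on SiO2, CH2Cl2, rt; used crude
Reagents that add atoms: water, O
Why: Mild acetal hydrolysis of the dimethyl ketal, chosen to be faster than enolisation so that the β,γ-unsaturated ketone is neither conjugated nor epimerised at C5 or C7; no new stereocentre is formed.

Step 9
Reactants: 19 β,γ-unsaturated ketone
Product: 20 6β-hydroxy-10β-methyl-10α-[(1S)-1-(methylsulfonyloxy)-2-(TBSO)ethyl]-5β,7β-bis[3-(TBSO)prop-1-en-2-yl]cyclohex-8-ene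
Conditions: LiBH(s-Bu)3, THF, −78 °C; aq. NH4Cl
Reagents that add atoms: none
Why: Ketone reduction by a bulky hydride from the α face (equatorial attack; the β face is blocked by the syn-axial C10 methyl group) gives the axial 6β-alcohol, cis to both side chains.

Step 10
Reactants: 20 6β-alcohol; 21 angelic anhydride
Product: 23 6β-angelate of 20, via lithium alkoxide 22 (not isolated)
Conditions: LiN(SiMe3)2 (1.05 equiv), THF, −78 °C; 21, −78 to 0 °C
Reagents that add atoms: none
Why: O-Acylation of a preformed lithium alkoxide with the anhydride at low temperature, a method that transfers the angeloyl group to hindered alcohols without Z to E isomerisation; no stereocentre changes.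

Step 11
Reactants: 23 angelate
Product: 25 6β-angeloyloxy-5β,7β-bis(3-hydroxyprop-1-en-2-yl)-10β-methyl-10α-[(2R)-oxiran-2-yl]cyclohex-8-ene, via triol mesylate 24 (not isolated)
Conditions: Bu4NF (3.5 equiv), THF, 0 °C to rt
Reagents that add atoms: none
Why: Fluoride desilylation followed by intramolecular Williamson closure: the C2 alkoxide displaces the C1 mesylate by a 3-exo-tet substitution with inversion, turning the (1S)-mesylate into the (R)-oxirane of the target.

Step 12
Reactants: 25 epoxy diol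
Product: 26 6β-angeloyloxy-10β-methyl-10α-[(2R)-oxiran-2-yl]-5β,7β-bis(3-oxoprop-1-en-2-yl)cyclohex-8-ene
Conditions: MnO2 (activated, excess), CH2Cl2, rt
Reagents that add atoms: none
Why: Chemoselective MnO2 oxidation of the two primary allylic alcohols to 2-substituted acroleins; the epoxide, the angelate and the ring alkene are untouched.

Step 13
Reactants: 26 epoxy dialdehyde
Product: 28 lactol of 1 (C12 hemiacetal as a mixture of anomers), via diol dialdehyde 27 (not isolated)
Conditions: OsO4 (2 mol %), NMO (1.5 equiv), acetone/H2O (4:1), 0 °C to rt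
Reagents that add atoms: N-methylmorpholine N-oxide, C[N+]1([O-])CCOCC1; water, O
Why: Upjohn dihydroxylation of the only electron-rich alkene (the two enals and the angelate are electron-poor) from the α face, anti to the pseudo-axial C10 methyl group and the C7 side chain, sets the 8α,9α-diol; the 8α-hydroxyl then closes onto the C7 formyl group to give the trans-fused lactol.

Step 14
Reactants: 28 lactol
Product: 1 target (5β-(3-oxoprop-1-en-2-yl), 6β-angeloyloxy, 7β,8α-fused α-methylene-γ-lactone, 9α-hydroxy, 10β-methyl, 10α-[(R)-oxiranyl])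
Conditions: MnO2 (activated), CH2Cl2, rt
Reagents that add atoms: none
Why: MnO2 oxidation of an allylic-type lactol to the α-methylene-γ-butyrolactone, as in the known MnO2 conversion of 2-methylene-1,4-diols to such lactones; the free axial 9α-alcohol is not allylic and is not oxidised.

**Compound list**

1 | target: 6β-angelate of the 7β,8α-fused α-methylene-γ-lactone bearing 5β-(3-oxoprop-1-en-2-yl), 9α-OH, 10β-Me, 10α-[(R)-oxiranyl] | C=C1C(=O)O[C@@H]2[C@@H]1[C@@H](OC(=O)/C(C)=C\C)[C@@H](C(=C)C=O)[C@](C)([C@@H]1CO1)[C@@H]2O | target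
2 | o-cresol (2-methylphenol) | Cc1ccccc1O | starting material
3 | 4,4-dimethoxy-2-methylcyclohexa-2,5-dien-1-one | CC1=CC(OC)(OC)C=CC1=O | intermediate
4 | 2-bromoprop-2-en-1-ol | C=C(Br)CO | starting material
5 | (2-bromoprop-2-en-1-yloxy)(tert-butyl)dimethylsilane | C=C(Br)CO[Si](C)(C)C(C)(C)C | intermediate
6 | 2-[3-(TBSO)prop-1-en-2-yl]-4,4,5,5-tetramethyl-1,3,2-dioxaborolane | C=C(CO[Si](C)(C)C(C)(C)C)B1OC(C)(C)C(C)(C)O1 | intermediate
7 | 4-methoxy-2-methylphenol | COc1ccc(O)c(C)c1 | intermediate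
8 | (5R)-4,4-dimethoxy-2-methyl-5-[3-(TBSO)prop-1-en-2-yl]cyclohex-2-en-1-one | C1[C@H](C(=C)CO[Si](C)(C)C(C)(C)C)C(OC)(OC)C=C(C)C1=O | intermediate
9 | (tert-butyldimethylsilyloxy)acetaldehyde | O=CCO[Si](C)(C)C(C)(C)C | starting material
10 | [3-(TBSO)prop-1-en-2-yl]lithium | [Li]C(=C)CO[Si](C)(C)C(C)(C)C | intermediate
11 | lithium bis[3-(TBSO)prop-1-en-2-yl]cuprate, LiCu(C9H19OSi)2 | [Li+].C=C(CO[Si](C)(C)C(C)(C)C)[Cu-]C(=C)CO[Si](C)(C)C(C)(C)C | intermediate
12 | lithium C9,C10-enolate after cuprate addition (5β,7α side chains) | C1[C@H](C(=C)CO[Si](C)(C)C(C)(C)C)C(OC)(OC)[C@@H](C(=C)CO[Si](C)(C)C(C)(C)C)C(C)=C1O[Li] | intermediate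
13 | lithium (1S)-aldolate (10β-Me, 10α side chain) | C1[C@H](C(=C)CO[Si](C)(C)C(C)(C)C)C(OC)(OC)[C@@H](C(=C)CO[Si](C)(C)C(C)(C)C)[C@](C)([C@H](O[Li])CO[Si](C)(C)C(C)(C)C)C1=O | intermediate
14 | 6,6-dimethoxy-10β-methyl-10α-[(1S)-1-(methylsulfonyloxy)-2-(TBSO)ethyl]-5β,7α-bis[3-(TBSO)prop-1-en-2-yl]cyclohexan-9-one | C1[C@H](C(=C)CO[Si](C)(C)C(C)(C)C)C(OC)(OC)[C@@H](C(=C)CO[Si](C)(C)C(C)(C)C)[C@](C)([C@H](OS(C)(=O)=O)CO[Si](C)(C)C(C)(C)C)C1=O | intermediate
15 | cyclohex-7-en-9-one analogue of 14 (C7 trigonal) | C1=C(C(=C)CO[Si](C)(C)C(C)(C)C)C(OC)(OC)[C@@H](C(=C)CO[Si](C)(C)C(C)(C)C)[C@](C)([C@H](OS(C)(=O)=O)CO[Si](C)(C)C(C)(C)C)C1=O | intermediate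
16 | diisobutylaluminium alkoxide of the 9β-allylic alcohol | C1=C(C(=C)CO[Si](C)(C)C(C)(C)C)C(OC)(OC)[C@@H](C(=C)CO[Si](C)(C)C(C)(C)C)[C@](C)([C@H](OS(C)(=O)=O)CO[Si](C)(C)C(C)(C)C)[C@H]1O[Al](CC(C)C)CC(C)C | intermediate
17 | 9β-allylic methyl carbonate | C1=C(C(=C)CO[Si](C)(C)C(C)(C)C)C(OC)(OC)[C@@H](C(=C)CO[Si](C)(C)C(C)(C)C)[C@](C)([C@H](OS(C)(=O)=O)CO[Si](C)(C)C(C)(C)C)[C@H]1OC(=O)OC | intermediate
18 | cyclohex-8-ene ketal with 5β,7β side chains | C=1[C@@H](C(=C)CO[Si](C)(C)C(C)(C)C)C(OC)(OC)[C@@H](C(=C)CO[Si](C)(C)C(C)(C)C)[C@](C)([C@H](OS(C)(=O)=O)CO[Si](C)(C)C(C)(C)C)C1 | intermediate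
19 | cyclohex-8-en-6-one with 5β,7β side chains | C=1[C@@H](C(=C)CO[Si](C)(C)C(C)(C)C)C(=O)[C@@H](C(=C)CO[Si](C)(C)C(C)(C)C)[C@](C)([C@H](OS(C)(=O)=O)CO[Si](C)(C)C(C)(C)C)C1 | intermediate
20 | 6β-alcohol | C=1[C@@H](C(=C)CO[Si](C)(C)C(C)(C)C)[C@@H](O)[C@@H](C(=C)CO[Si](C)(C)C(C)(C)C)[C@](C)([C@H](OS(C)(=O)=O)CO[Si](C)(C)C(C)(C)C)C1 | intermediate
21 | angelic anhydride, (Z)-2-methylbut-2-enoic anhydride | C/C=C(C)\C(=O)OC(=O)/C(C)=C\C | starting material
22 | lithium alkoxide of 20 | C=1[C@@H](C(=C)CO[Si](C)(C)C(C)(C)C)[C@@H](O[Li])[C@@H](C(=C)CO[Si](C)(C)C(C)(C)C)[C@](C)([C@H](OS(C)(=O)=O)CO[Si](C)(C)C(C)(C)C)C1 | intermediate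
23 | 6β-angelate, tris-TBS ether, (1S)-mesylate | C=1[C@@H](C(=C)CO[Si](C)(C)C(C)(C)C)[C@@H](OC(=O)/C(C)=C\C)[C@@H](C(=C)CO[Si](C)(C)C(C)(C)C)[C@](C)([C@H](OS(C)(=O)=O)CO[Si](C)(C)C(C)(C)C)C1 | intermediate
24 | desilylated triol (1S)-mesylate | C=1[C@@H](C(=C)CO)[C@@H](OC(=O)/C(C)=C\C)[C@@H](C(=C)CO)[C@](C)([C@H](OS(C)(=O)=O)CO)C1 | intermediate
25 | epoxy diol, (R)-oxirane | C=1[C@@H](C(=C)CO)[C@@H](OC(=O)/C(C)=C\C)[C@@H](C(=C)CO)[C@](C)([C@@H]2CO2)C1 | intermediate
26 | epoxy dialdehyde | C=1[C@@H](C(=C)C=O)[C@@H](OC(=O)/C(C)=C\C)[C@@H](C(=C)C=O)[C@](C)([C@@H]2CO2)C1 | intermediate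
27 | 8α,9α-diol dialdehyde | O[C@@H]1[C@@H](C(=C)C=O)[C@@H](OC(=O)/C(C)=C\C)[C@@H](C(=C)C=O)[C@](C)([C@@H]2CO2)[C@@H]1O | intermediate
28 | lactol of 1 (C12 hemiacetal, anomeric mixture) | C=C1C(O)O[C@@H]2[C@@H]1[C@@H](OC(=O)/C(C)=C\C)[C@@H](C(=C)C=O)[C@](C)([C@@H]1CO1)[C@@H]2O | intermediate

**Step count and risk**

Total: 14 steps. Longest linear sequence: 14 steps (4 to 1); 12 steps from o-cresol 2.

The three steps most likely to fail:

Step 4 (three-component coupling). The hindered tetrasubstituted enolate may protonate the aldehyde, the aldol may reverse before trapping, or the C1 sense may erode. The fallback sets out from 8 and comes back at 14. The cuprate 11 is added to 8 in the presence of Me3SiCl and the trimethylsilyl enol ether F1 is isolated. MeLi in THF at 0 °C then regenerates the copper-free lithium enolate 12, which is added to 9 at −78 °C and worked up to the isolated β-hydroxy ketone F2, so the C1 configuration can be checked before committing. MsCl/Et3N in CH2Cl2 converts F2 into 14.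

Step 7 (formate hydrogenolysis). Hydride may be delivered to C9, or through the pendant alkene, giving conjugated dienes, and the C7 face depends on the C9 face set in step 6. The fallback sets out from 14 and comes back at 19, bypassing steps 5 to 8. KN(SiMe3)2 and 2-[N,N-bis(trifluoromethylsulfonyl)amino]-5-chloropyridine give the C9 enol triflate F3, and wet oxalic acid on SiO2 unmasks the C6 ketone F4, which still carries the 7α side chain. The doubly activated C7–H is removed with KN(SiMe3)2 at −78 °C to give the potassium dienolate F5. Kinetic protonation with 2,6-di-tert-butylphenol, anti to the C5 substituent, gives the 7β ketone F6. Pd(OAc)2/PPh3/HCO2H/Bu3N in DMF at 60 °C (reduction of the enol triflate) then gives 19.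

Step 10 (angeloylation). The 6β-hydroxyl is axial, flanked by two branched carbons and syn-axial to the C10 methyl group, so acyl transfer may stall or the angelate may isomerise under forcing. The fallback sets out from 20 and comes back at 23 and builds the (Z)-alkene on the ester instead of transferring it. Esterification with 2-[bis(2,2,2-trifluoroethoxy)phosphoryl]propanoic acid (DCC, DMAP) gives the phosphonate ester F7. KN(SiMe3)2/18-crown-6 at −78 °C gives its potassium carbanion F8, and Still–Gennari olefination with acetaldehyde gives the (Z)-2-methylbut-2-enoate 23.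

**Further compounds**

F1 | step 4 | trimethylsilyl enol ether of the cuprate adduct (5β,7α side chains) | C1[C@H](C(=C)CO[Si](C)(C)C(C)(C)C)C(OC)(OC)[C@@H](C(=C)CO[Si](C)(C)C(C)(C)C)C(C)=C1O[Si](C)(C)C
F2 | step 4 | (1S)-β-hydroxy ketone (free aldol corresponding to 14) | C1[C@H](C(=C)CO[Si](C)(C)C(C)(C)C)C(OC)(OC)[C@@H](C(=C)CO[Si](C)(C)C(C)(C)C)[C@](C)([C@H](O)CO[Si](C)(C)C(C)(C)C)C1=O
F3 | step 7 | C9 enol triflate of 14 (7α side chain, ketal intact) | C=1[C@H](C(=C)CO[Si](C)(C)C(C)(C)C)C(OC)(OC)[C@@H](C(=C)CO[Si](C)(C)C(C)(C)C)[C@](C)([C@H](OS(C)(=O)=O)CO[Si](C)(C)C(C)(C)C)C1OS(=O)(=O)C(F)(F)F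
F4 | step 7 | C6 ketone enol triflate with 7α side chain | C=1[C@H](C(=C)CO[Si](C)(C)C(C)(C)C)C(=O)[C@@H](C(=C)CO[Si](C)(C)C(C)(C)C)[C@](C)([C@H](OS(C)(=O)=O)CO[Si](C)(C)C(C)(C)C)C1OS(=O)(=O)C(F)(F)F
F5 | step 7 | potassium C6,C7-dienolate of F4 | C=1C(C(=C)CO[Si](C)(C)C(C)(C)C)=C(O[K])[C@@H](C(=C)CO[Si](C)(C)C(C)(C)C)[C@](C)([C@H](OS(C)(=O)=O)CO[Si](C)(C)C(C)(C)C)C1OS(=O)(=O)C(F)(F)F
F6 | step 7 | C6 ketone enol triflate with 7β side chain | C=1[C@@H](C(=C)CO[Si](C)(C)C(C)(C)C)C(=O)[C@@H](C(=C)CO[Si](C)(C)C(C)(C)C)[C@](C)([C@H](OS(C)(=O)=O)CO[Si](C)(C)C(C)(C)C)C1OS(=O)(=O)C(F)(F)F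
F7 | step 10 | 6β-O-{2-[bis(2,2,2-trifluoroethoxy)phosphoryl]propanoyl} ester of 20 | C=1[C@@H](C(=C)CO[Si](C)(C)C(C)(C)C)[C@@H](OC(=O)C(C)P(=O)(OCC(F)(F)F)OCC(F)(F)F)[C@@H](C(=C)CO[Si](C)(C)C(C)(C)C)[C@](C)([C@H](OS(C)(=O)=O)CO[Si](C)(C)C(C)(C)C)C1
F8 | step 10 | potassium carbanion of F7 | C=1[C@@H](C(=C)CO[Si](C)(C)C(C)(C)C)[C@@H](OC(=O)[C-](C)P(=O)(OCC(F)(F)F)OCC(F)(F)F)[C@@H](C(=C)CO[Si](C)(C)C(C)(C)C)[C@](C)([C@H](OS(C)(=O)=O)CO[Si](C)(C)C(C)(C)C)C1.[K+]
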